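The route rests on cutting the C4–C3 bond (chromane numbering) of the dihydropyran ring D fused to ring B. The CH2–CH(OH) pair is read as a hydride-opened cis-3,4-epoxide, and that epoxide as the product of an intramolecular sulfonium-ylide epoxidation: benzylic C4, flanked by the two ring-B oxygens (on C2' and C4'), carries a chiral sulfonium ylide, and C3 is a non-enolisable aldehyde on the gem-dimethyl carbon C2. One operation forms C4–C3, closes ring D and the oxirane, and fixes C3 as R. The precursor is an open aryl ether, a 2-(chloromethyl)phenyl ether of 2-hydroxy-2-methylpropanal. Hydride opening, borylation, Suzuki coupling with a 6-prenyl-3-iodochromone and MOM removal finish the synthesis.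

Key step: step 5

Assumption: the (2S,5S)-sulfide 7 is taken as a purchasable reagent (otherwise two steps from (2R,5R)-hexane-2,5-diol), and its sense of induction is assigned by analogy with intermolecular benzylidene transfer from 2,5-dimethylthiolanium ylides; should the tethered case run the other way, the (2R,5R)-sulfide is used instead.

Step 1
Reactants: 1 2,6-dihydroxybenzaldehyde; 2 ethyl 2-bromo-2-methylpropanoate
Product: 3 ethyl 2-(2-formyl-3-hydroxyphenoxy)-2-methylpropanoate
Conditions: K2CO3, DMF, 70 °C
Reagents that add atoms: none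
Why: Williamson-type etherification of a phenoxide with a tertiary α-bromo ester; it should stop at the mono-ether because the remaining hydroxyl is locked in a hydrogen bond to the formyl group.

Step 2
Reactants: 3 ethyl 2-(2-formyl-3-hydroxyphenoxy)-2-methylpropanoate
Product: 4 ethyl 2-[2-formyl-3-(methoxymethoxy)phenoxy]-2-methylpropanoate
Conditions: MOMCl, i-Pr2NEt, CH2Cl2, 0 °C to rt
Reagents that add atoms: chloromethyl methyl ether (MOMCl), COCCl
Why: MOM acetal formation on the phenol; the group is stable to hydride, base and ylide chemistry and later directs the ortho-lithiation.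

Step 3
Reactants: 4 ethyl 2-[2-formyl-3-(methoxymethoxy)phenoxy]-2-methylpropanoate
Product: 5 2-[2-(hydroxymethyl)-3-(methoxymethoxy)phenoxy]-2-methylpropanal
Conditions: DIBAL-H (2.2 equiv), CH2Cl2, −78 °C; MeOH, then aq Rochelle salt
Reagents that add atoms: none
Why: Low-temperature DIBAL reduction should take the aryl aldehyde to the benzylic alcohol and stop the hindered α-aryloxy ester at the aluminium hemiacetal, which gives the aldehyde on work-up (partial ester reduction).

Step 4
Reactants: 5 2-[2-(hydroxymethyl)-3-(methoxymethoxy)phenoxy]-2-methylpropanal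
Product: 6 2-[2-(chloromethyl)-3-(methoxymethoxy)phenoxy]-2-methylpropanal
Conditions: MsCl, Et3N, CH2Cl2, 0 °C to rt; used crude
Reagents that add atoms: methanesulfonyl chloride, CS(=O)(=O)Cl
Why: Mesylation followed by in situ chloride displacement, which is fast for a benzylic carbon activated by two ortho oxygens; the non-enolisable aldehyde is untouched.

Step 5
Reactants: 6 2-[2-(chloromethyl)-3-(methoxymethoxy)phenoxy]-2-methylpropanal; 7 (2S,5S)-2,5-dimethylthiolane
Product: 9 (3R,4R)-3,4-epoxy-5-(methoxymethoxy)-2,2-dimethylchromane, via benzylic sulfonium chloride 8 (not isolated)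
Conditions: 7 (1.2 equiv), NaI (10 mol%), MeCN, rt; then KOH (powder), MeCN/H2O 9:1, 0 °C; filtration through basic alumina
Reagents that add atoms: none
Why: The sulfide displaces the activated benzylic chloride to give sulfonium salt 8; KOH forms the benzylic ylide, which adds to the tethered aldehyde, and the anti betaine expels the sulfide, so the C4–C3 bond and the oxirane form in one operation. This is an intramolecular chiral-sulfide-mediated Corey–Chaykovsky epoxidation, closest to asymmetric benzylidene transfer from chiral benzylsulfonium salts and to sulfur-ylide epoxy-annulations that give cis-fused epoxides. Ring D closes 6-exo-trig through the C–C bond and the oxirane closes 3-exo-tet through O–C4 displacement. C4 is set by attack on the ylide face left open by the thiolane methyl groups (reagent control), and C3 is tied to C4 because only the betaine with O and S trans can close and the oxirane must be cis-fused, while the syn betaine should revert. The step needs enantiofacial selectivity, which the C2-symmetric sulfide supplies through a single sulfonium and ylide, and cyclisation ahead of hydrolysis or intermolecular reaction, which the gem-dimethyl (Thorpe–Ingold) bias, the six-membered transition state and the absence of any enolisable carbonyl secure. The sulfide is released unchanged and is recovered.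

Step 6
Reactants: 9 (3R,4R)-3,4-epoxy-5-(methoxymethoxy)-2,2-dimethylchromane
Product: 10 (3R)-5-(methoxymethoxy)-2,2-dimethylchroman-3-ol
Conditions: LiAlH4, THF, 0 °C; aq NaOH work-up
Reagents that add atoms: none
Why: Regioselective hydride opening of the epoxide at the benzylic and less hindered C4 (C3 is neopentyl); the C3–O bond is not touched, so the R configuration is kept.

Step 7
Reactants: 10 (3R)-5-(methoxymethoxy)-2,2-dimethylchroman-3-ol
Product: 11 (3R)-5-(methoxymethoxy)-2,2-dimethyl-6-(4,4,5,5-tetramethyl-1,3,2-dioxaborolan-2-yl)chroman-3-ol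
Conditions: n-BuLi (2.5 equiv), TMEDA, THF, −20 to 0 °C; then i-PrOBpin, −78 °C to rt; aq NH4Cl
Reagents that add atoms: 2-isopropoxy-4,4,5,5-tetramethyl-1,3,2-dioxaborolane, CC(C)OB1OC(C)(C)C(C)(C)O1
Why: Directed ortho-metalation by the MOM ether, whose only free ortho position is C6 (the future C1' of ring B), after the alcohol is deprotonated by the first equivalent of base; borate trapping gives the pinacol boronate.

Step 8
Reactants: 12 2,4,6-trihydroxyacetophenone
Product: 13 1-[2,6-dihydroxy-4-(methoxymethoxy)phenyl]ethan-1-one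
Conditions: MOMCl (1.05 equiv), i-Pr2NEt, CH2Cl2, 0 °C
Reagents that add atoms: chloromethyl methyl ether (MOMCl), COCCl
Why: Selective MOM protection of the 4-hydroxyl, the only one not hydrogen-bonded to the ketone and the most acidic.

Step 9
Reactants: 13 1-[2,6-dihydroxy-4-(methoxymethoxy)phenyl]ethan-1-one; 14 3-chloro-3-methylbut-1-yne
Product: 15 1-[2-hydroxy-4-(methoxymethoxy)-6-(2-methylbut-3-yn-2-yloxy)phenyl]ethan-1-one
Conditions: DBU, CuCl2 (1 mol%), MeCN, 0 °C to rt
Reagents that add atoms: none
Why: Copper-catalysed propargylic etherification of a phenol with a tertiary propargyl chloride; mono-alkylation is expected because the second hydroxyl then stays chelated to the ketone.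

Step 10
Reactants: 15 1-[2-hydroxy-4-(methoxymethoxy)-6-(2-methylbut-3-yn-2-yloxy)phenyl]ethan-1-one
Product: 16 1-[2-hydroxy-4-(methoxymethoxy)-6-(2-methylbut-3-en-2-yloxy)phenyl]ethan-1-one
Conditions: H2 (1 atm), Lindlar catalyst (Pd on CaCO3 poisoned with Pb(OAc)2), quinoline, EtOAc, rt
Reagents that add atoms: none
Why: Lindlar semi-hydrogenation of the terminal alkyne to the 1,1-dimethylallyl ether; the ketone and the MOM ether are inert.

Step 11
Reactants: 16 1-[2-hydroxy-4-(methoxymethoxy)-6-(2-methylbut-3-en-2-yloxy)phenyl]ethan-1-one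
Product: 17 (E)-3-(dimethylamino)-1-[2-hydroxy-4-(methoxymethoxy)-6-(2-methylbut-3-en-2-yloxy)phenyl]prop-2-en-1-one
Conditions: t-BuOCH(NMe2)2 (Bredereck's reagent), THF, 40 °C
Reagents that add atoms: tert-butoxybis(dimethylamino)methane, CN(C)C(OC(C)(C)C)N(C)C
Why: Enaminone condensation at the acetyl methyl group; the low temperature should keep the aryl 1,1-dimethylallyl ether from rearranging before the ring oxygen is committed.

Step 12
Reactants: 17 (E)-3-(dimethylamino)-1-[2-hydroxy-4-(methoxymethoxy)-6-(2-methylbut-3-en-2-yloxy)phenyl]prop-2-en-1-one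
Product: 18 3-iodo-7-(methoxymethoxy)-5-(2-methylbut-3-en-2-yloxy)-4H-chromen-4-one
Conditions: I2, pyridine, CHCl3, rt
Reagents that add atoms: iodine, II
Why: Iodination of the enaminone α-carbon and cyclisation by the free phenol with loss of dimethylamine (iodocyclisation to a 3-iodochromone); the only free hydroxyl becomes the ring oxygen, so the allyl ether is left on O5.

Step 13
Reactants: 18 3-iodo-7-(methoxymethoxy)-5-(2-methylbut-3-en-2-yloxy)-4H-chromen-4-one
Product: 19 5-hydroxy-3-iodo-7-(methoxymethoxy)-6-(3-methylbut-2-en-1-yl)-4H-chromen-4-one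
Conditions: PhMe, 110 °C, sealed tube
Reagents that add atoms: none
Why: Aromatic Claisen rearrangement; C6 is the only open ortho position of O5, and the [3,3] shift turns the 1,1-dimethylallyl ether into the linear prenyl group and returns the chelated 5-hydroxyl.

Step 14
Reactants: 19 5-hydroxy-3-iodo-7-(methoxymethoxy)-6-(3-methylbut-2-en-1-yl)-4H-chromen-4-one; 11 (3R)-5-(methoxymethoxy)-2,2-dimethyl-6-(4,4,5,5-tetramethyl-1,3,2-dioxaborolan-2-yl)chroman-3-ol
Product: 20 5-hydroxy-3-[(3R)-3-hydroxy-5-(methoxymethoxy)-2,2-dimethylchroman-6-yl]-7-(methoxymethoxy)-6-(3-methylbut-2-en-1-yl)-4H-chromen-4-one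
Conditions: Pd(dppf)Cl2 (5 mol%), K2CO3, 1,4-dioxane/H2O 5:1, 70 °C
Reagents that add atoms: none
Why: Suzuki–Miyaura coupling; oxidative addition is fast at the C3–I bond of the chromone (a vinylogous acyl iodide), and the free alcohol and chelated phenol are tolerated.

Step 15
Reactants: 20 5-hydroxy-3-[(3R)-3-hydroxy-5-(methoxymethoxy)-2,2-dimethylchroman-6-yl]-7-(methoxymethoxy)-6-(3-methylbut-2-en-1-yl)-4H-chromen-4-one
Product: 21 5,7-dihydroxy-3-[(3R)-3,5-dihydroxy-2,2-dimethylchroman-6-yl]-6-(3-methylbut-2-en-1-yl)-4H-chromen-4-one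
Conditions: 3 M aq HCl, MeOH, 45 °C
Reagents that add atoms: none
Why: Acid-catalysed methanolysis of both aryl MOM acetals under conditions mild enough to leave the prenyl group, the tertiary aryl ether of ring D and the C3 carbinol intact.

Compound list
1 | 2,6-dihydroxybenzaldehyde | O=Cc1c(O)cccc1O | starting material
2 | ethyl 2-bromo-2-methylpropanoate | CCOC(=O)C(C)(C)Br | starting material
3 | ethyl 2-(2-formyl-3-hydroxyphenoxy)-2-methylpropanoate | CCOC(=O)C(C)(C)Oc1cccc(O)c1C=O | intermediate
4 | ethyl 2-[2-formyl-3-(methoxymethoxy)phenoxy]-2-methylpropanoate | CCOC(=O)C(C)(C)Oc1cccc(OCOC)c1C=O | intermediate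
5 | 2-[2-(hydroxymethyl)-3-(methoxymethoxy)phenoxy]-2-methylpropanal | CC(C)(C=O)Oc1cccc(OCOC)c1CO | intermediate
6 | 2-[2-(chloromethyl)-3-(methoxymethoxy)phenoxy]-2-methylpropanal | CC(C)(C=O)Oc1cccc(OCOC)c1CCl | intermediate
7 | (2S,5S)-2,5-dimethylthiolane (chiral sulfide, recovered) | C[C@H]1CC[C@H](C)S1 | starting material
8 | (2S,5S)-1-{2-(methoxymethoxy)-6-[(2-methyl-1-oxopropan-2-yl)oxy]benzyl}-2,5-dimethylthiolanium chloride (not isolated) | C[C@H]1CC[C@H](C)[S+]1Cc1c(OCOC)cccc1OC(C)(C)C=O.[Cl-] | intermediate
9 | (3R,4R)-3,4-epoxy-5-(methoxymethoxy)-2,2-dimethylchromane | COCOc1cccc2OC(C)(C)[C@@H]3O[C@@H]3c12 | intermediate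
10 | (3R)-5-(methoxymethoxy)-2,2-dimethylchroman-3-ol | COCOc1cccc2OC(C)(C)[C@H](O)Cc12 | intermediate
11 | (3R)-5-(methoxymethoxy)-2,2-dimethyl-6-(4,4,5,5-tetramethyl-1,3,2-dioxaborolan-2-yl)chroman-3-ol | COCOc1c(B2OC(C)(C)C(C)(C)O2)ccc2OC(C)(C)[C@H](O)Cc12 | intermediate
12 | 2,4,6-trihydroxyacetophenone | CC(=O)c1c(O)cc(O)cc1O | starting material
13 | 1-[2,6-dihydroxy-4-(methoxymethoxy)phenyl]ethan-1-one | CC(=O)c1c(O)cc(OCOC)cc1O | intermediate
14 | 3-chloro-3-methylbut-1-yne | C#CC(C)(C)Cl | starting material
15 | 1-[2-hydroxy-4-(methoxymethoxy)-6-(2-methylbut-3-yn-2-yloxy)phenyl]ethan-1-one | CC(=O)c1c(O)cc(OCOC)cc1OC(C)(C)C#C | intermediate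
16 | 1-[2-hydroxy-4-(methoxymethoxy)-6-(2-methylbut-3-en-2-yloxy)phenyl]ethan-1-one | CC(=O)c1c(O)cc(OCOC)cc1OC(C)(C)C=C | intermediate
17 | (E)-3-(dimethylamino)-1-[2-hydroxy-4-(methoxymethoxy)-6-(2-methylbut-3-en-2-yloxy)phenyl]prop-2-en-1-one | CN(C)/C=C/C(=O)c1c(O)cc(OCOC)cc1OC(C)(C)C=C | intermediate
18 | 3-iodo-7-(methoxymethoxy)-5-(2-methylbut-3-en-2-yloxy)-4H-chromen-4-one | COCOc1cc(OC(C)(C)C=C)c2c(c1)occ(I)c2=O | intermediate
19 | 5-hydroxy-3-iodo-7-(methoxymethoxy)-6-(3-methylbut-2-en-1-yl)-4H-chromen-4-one | COCOc1cc2occ(I)c(=O)c2c(O)c1CC=C(C)C | intermediate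
20 | 5-hydroxy-3-[(3R)-3-hydroxy-5-(methoxymethoxy)-2,2-dimethylchroman-6-yl]-7-(methoxymethoxy)-6-(3-methylbut-2-en-1-yl)-4H-chromen-4-one | COCOc1cc2occ(-c3ccc4OC(C)(C)[C@H](O)Cc4c3OCOC)c(=O)c2c(O)c1CC=C(C)C | intermediate
21 | 5,7-dihydroxy-3-[(3R)-3,5-dihydroxy-2,2-dimethylchroman-6-yl]-6-(3-methylbut-2-en-1-yl)-4H-chromen-4-one (CNP0194496.1) | CC(C)=CCc1c(O)cc2occ(-c3ccc4c(c3O)C[C@@H](O)C(C)(C)O4)c(=O)c2c1O | target

Total step count: 15. Longest linear sequence: 9 steps (steps 1 to 7, then 14 and 15); the chromone branch (steps 8 to 13) runs in parallel.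

Steps most likely to fail

Step 5. Enantiofacial control by the sulfide may erode in the tethered case, the reaction may stall at a betaine that cannot close, or the very labile benzylic chloride or sulfonium salt may solvolyse before the ylide forms. The fallback sets out from 6 and comes back at 9, and moves the stereochemical control to a catalytic epoxidation of an olefin. Chloride 6 is heated with PPh3 in MeCN to give {2-(methoxymethoxy)-6-[(2-methyl-1-oxopropan-2-yl)oxy]benzyl}triphenylphosphonium chloride F1. K2CO3 in THF then triggers an intramolecular Wittig olefination, which closes the same C4–C3 bond as a double bond and gives 5-(methoxymethoxy)-2,2-dimethyl-2H-chromene F2. Jacobsen epoxidation of this cis-olefin with the (R,R)-(salen)MnCl catalyst (trivalent manganese), NaOCl and 4-phenylpyridine N-oxide in CH2Cl2 at 0 °C should give epoxide 9, by analogy with other 2,2-dimethylchromenes.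

Step 7. The neighbouring lithium alkoxide may slow or misdirect the ring lithiation, and the electron-rich boronate may protodeboronate during work-up. The fallback sets out from 10 and comes back at 11, and replaces deprotonation by electrophilic halogenation and palladium-catalysed borylation. Brief HCl/MeOH treatment of 10 gives (3R)-2,2-dimethylchromane-3,5-diol F3. NBS with catalytic i-Pr2NH in CH2Cl2 at low temperature brominates ortho to the free phenol, a position that is also para to the ring oxygen, to give (3R)-6-bromo-2,2-dimethylchromane-3,5-diol F4. MOMCl and i-Pr2NEt reprotect the phenol selectively to give (3R)-6-bromo-5-(methoxymethoxy)-2,2-dimethylchroman-3-ol F5. Miyaura borylation (B2pin2, Pd(dppf)Cl2, KOAc, 1,4-dioxane, 85 °C) returns boronate 11.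

Step 14. Protodeboronation of the ortho-alkoxy boronate and hydroxide-induced opening of the pyranone ring may outrun transmetalation, and the free 5-hydroxyl may slow the coupling. The fallback sets out from 10 and 19 and comes back at 21, and uses a base-free Negishi coupling. Iodochromone 19 is protected with NaH and MOMCl in DMF to give 3-iodo-5,7-bis(methoxymethoxy)-6-(3-methylbut-2-en-1-yl)-4H-chromen-4-one F6. Alcohol 10 is lithiated as in step 7 and transmetalated with ZnCl2 to the arylzinc chloride lithium alkoxide F7, which is not isolated. Coupling of F7 with F6 (Pd(PPh3)4, THF, 50 °C) gives 3-[(3R)-3-hydroxy-5-(methoxymethoxy)-2,2-dimethylchroman-6-yl]-5,7-bis(methoxymethoxy)-6-(3-methylbut-2-en-1-yl)-4H-chromen-4-one F8, which under the conditions of step 15 gives 21.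

Further compounds
F1 | step 5 | {2-(methoxymethoxy)-6-[(2-methyl-1-oxopropan-2-yl)oxy]benzyl}triphenylphosphonium chloride | O=CC(C)(C)Oc1cccc(OCOC)c1C[P+](c1ccccc1)(c1ccccc1)c1ccccc1.[Cl-]
F2 | step 5 | 5-(methoxymethoxy)-2,2-dimethyl-2H-chromene | COCOc1cccc2OC(C)(C)C=Cc12
F3 | step 7 | (3R)-2,2-dimethylchromane-3,5-diol | Oc1cccc2OC(C)(C)[C@H](O)Cc12
F4 | step 7 | (3R)-6-bromo-2,2-dimethylchromane-3,5-diol | Oc1c(Br)ccc2OC(C)(C)[C@H](O)Cc12
F5 | step 7 | (3R)-6-bromo-5-(methoxymethoxy)-2,2-dimethylchroman-3-ol | COCOc1c(Br)ccc2OC(C)(C)[C@H](O)Cc12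
F6 | step 14 | 3-iodo-5,7-bis(methoxymethoxy)-6-(3-methylbut-2-en-1-yl)-4H-chromen-4-one | COCOc1cc2occ(I)c(=O)c2c(OCOC)c1CC=C(C)C
F7 | step 14 | [(3R)-3-(lithiooxy)-5-(methoxymethoxy)-2,2-dimethylchroman-6-yl]zinc chloride | COCOc1c([Zn]Cl)ccc2OC(C)(C)[C@H](O[Li])Cc12
F8 | step 14 | 3-[(3R)-3-hydroxy-5-(methoxymethoxy)-2,2-dimethylchroman-6-yl]-5,7-bis(methoxymethoxy)-6-(3-methylbut-2-en-1-yl)-4H-chromen-4-one | COCOc1cc2occ(-c3ccc4OC(C)(C)[C@H](O)Cc4c3OCOC)c(=O)c2c(OCOC)c1CC=C(C)C
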